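Free catalyst, catalyst intermediate A and catalyst intermediate B pass into one another in the proposed steps, so in the south-east run their sum stayed at 1 mM. I therefore counted the rate as a turnover frequency: target made per minute per mM of catalyst charged. In those steps, starting material binds free catalyst reversibly to give catalyst intermediate A, which coupling partner reversibly turns into target and free catalyst. Second substrate binds free catalyst reversibly to give catalyst intermediate B, which coupling partner turns into second product and free catalyst. Target reversibly becomes isomer of the product, and coupling partner also reacts with protic impurity to give quenched reagent.

| flask | starting material | second substrate | coupling partner | protic impurity | free catalyst | remark | time |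
|---|---|---|---|---|---|---|---|
| south-east | 20 mM | 20 mM | 60 mM | 6 mM | 1 mM | run made earlier |  |
| south | 10 mM | 20 mM | 60 mM | 6 mM | 1 mM | run made earlier |  |
| north | 15 mM | 20 mM | 60 mM | 6 mM | 1 mM | run made earlier |  |
| Friday's | 20 mM | 20.0 mM | 60.0 mM (fed, over 1.5 min) | 6.00 mM | 1.0 mM | all else is in the flask from the start; the feed brings no volume worth counting | 4.0 min |
| Monday's | 20 mM | 20.0 mM (fed, over 1.5 min) | 60.0 mM | 6.00 mM | 1.0 mM | all else is in the flask from the start; the feed brings no volume worth counting | 4.0 min |
| Saturday's | 20 mM | 20.0 mM | 60.0 mM | 6.00 mM | 1.0 mM | everything together at the start | 4.0 min |

| run | time / min | target / % |
|---|---|---|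
| south-east | 0.833 | 14 |
| south-east | 1.50 | 15 |
| south-east | 2.50 | 19 |
| south-east | 3.00 | 29 |
| south-east | 4.00 | 33 |
| south | 0.833 | 17 |
| south | 1.50 | 16 |
| south | 2.50 | 28 |
| south | 3.00 | 29 |
| south | 4.00 | 40 |
| north | 0.833 | 10 |
| north | 1.50 | 20 |
| north | 2.50 | 22 |
| north | 3.00 | 29 |
| north | 4.00 | 30 |

(scatter of a reading: 2 percentage points)

- the numbers in the tables scatter with a standard deviation of 2 percentage points
- what may be going on: starting material + free catalyst <-> catalyst intermediate A; coupling partner + catalyst intermediate A <-> free catalyst + target; second substrate + free catalyst <-> catalyst intermediate B; coupling partner + catalyst intermediate B -> free catalyst + second product; target <-> isomer of the product; coupling partner + protic impurity -> quenched reagent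

* which flask leads in amount of target, in percent of the starting material charged ("all alike" within 1.5 percentage points) (Friday's / Monday's / Saturday's / all alike)
* how much target is there at the end, in percent of the starting material charged: Friday's
* how much target is there at the end, in percent of the starting material charged: Monday's
* how much target is there at the end, in percent of the starting material charged: Saturday's

Up to its first reading at 0.833 min, the south-east run turned over at 3.36 /min. From there to 4.00 min it ran at 1.20 /min, slower by a factor of 2.80, as read through the scatter. Its mean over the run was about half of the early rate, so its end reading stood at that fraction of what the early rate, kept up, gives.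

If the rate follows coupling partner, protic impurity can take 6 mM of its 60 mM, a factor of 0.900. The south and south-east ends read as an order of 0.722 in starting material, which gives a factor of 0.749 if the starting material lost equals the target read at the end. That leaves a factor of 0.530 unaccounted for in this rough reckoning, which holds factors for the end of the run against the mean of a stretch.

The midpoints of the two stretches lie 2.00 min apart, so I took as my own measure the slowing time, the time in which the rate falls by a factor of 2.72: 1.94 min. It takes the fall as exponential, gives the shape of the south-east run and ranks no flask.

The forecast put Friday's flask at 27%, Monday's at 36% and Saturday's at 33%, with Monday's ahead, since “the second substrate arrives gradually, so less catalyst is diverted to intermediate B early on”.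

Monday's flask gave 32.3%, ahead of Saturday's 29.5% and Friday's 24.9%. That is the forecast's order, at lower values. In Monday's flask, the step from catalyst intermediate A to target had 71% of its turnover behind it at 2.00 min, and the slowing time, read from the south-east run, gives 73.7% for that moment.

    starting material + free catalyst ⇌ catalyst intermediate A (K = 68.0 /M, k = 209 /M/s)
    coupling partner + catalyst intermediate A ⇌ free catalyst + target (K = 0.760, k = 2.90 /M/s)
    second substrate + free catalyst ⇌ catalyst intermediate B (K = 11000 /M, k = 7.28 /M/s)
    coupling partner + catalyst intermediate B → free catalyst + second product (k = 1.00 /M/s)
    target ⇌ isomer of the product (K = 3.12, k = 0.00138 /s)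
    coupling partner + protic impurity → quenched reagent (k = 0.807 /M/s)

Read Monday's flask at 2.5 min instead: the slowing time scales its end value to 26.8%, and the computed value is 27.6%.

(The data come from a simulation with made-up constants, noise included.)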